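**Overview**

1. Numbering: C1 is the ring carbon carrying OH and C7 (the CH2OBz carbon), C2 the CHOH, C3 and C6 the ring CHOBz carbons, C4=C5 the alkene. O1, O2 and O3 lie on one face of the ring (the O-face), C7 and O6 on the other (the C7-face).
2. Cuts, in retrosynthetic order: O1 and O2 are masked as a ketal. The C3–O and C6–O benzoate bonds are cut together, which restores a C3=C4–C5=C6 diene. Then the C7–O benzoate and the C7 oxidation level are cut (CH2O back to CO2Me and CO2H). Last come the C1–O1 and C2–O2 bonds, which leaves benzoic acid.
3. Enabling feature: on the cyclohexene ring the benzoates at C3 and C6 are trans and 1,4 across C4=C5, the imprint of a trans-1,4-diacyloxylation of a cyclohexa-1,3-diene. C1 to C7 with cis oxygens on C1 and C2 is the skeleton of an ipso,ortho-cis-dihydroxylated benzoic acid.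
4. Forward order: the carbocycle is not built but taken over from benzoic acid by dearomatisation. The only ring formed is a temporary dioxolane on O1/O2 (step 3), reopened in step 7. C7 is reduced and benzoylated (steps 4 and 5), and step 6 installs both ring benzoates at once.
5. Stereochemistry: C1, C2 and the absolute configuration come from the enzyme in step 1. C3 and C6 are set relative to them in step 6: benzoate anti to palladium at C3 on the O-face, metal-delivered benzoate at C6 on the C7-face.

Key step: step 6

Remark on descriptors: in this numbering (used for all names instead of lowest locants) the target is (1R,2R,3R,6R). The descriptor at C1 changes along the route (S in 3 to 6, R in 7 and 9, S in 10, R in 11) only because the ranking of its neighbours changes; the arrangement set in step 1 is never altered.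

Assumption: the blocked mutant Cupriavidus necator B9 is obtained from a culture collection and used as a whole-cell catalyst; all chemicals are purchased.

**Route**

Step 1
Reactants: 1 benzoic acid
Product: 4 (1S,2R)-1,2-dihydroxycyclohexa-3,5-diene-1-carboxylic acid, via sodium benzoate 2 (not isolated), via sodium dienediol carboxylate 3 (not isolated)
Conditions: NaOH (1 equiv), resting cells of Cupriavidus necator B9 (benzoate 1,2-dioxygenase, no diol dehydrogenase), fructose, phosphate buffer pH 7.2, air, 30 °C; cells removed, then HCl to pH 3 at 0 °C, EtOAc extraction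
Reagents that add atoms: dioxygen, O=O
Why: The non-haem iron benzoate 1,2-dioxygenase adds both atoms of one O2 to the same face across the ipso and ortho carbons (enzymatic arene cis-dihydroxylation), and since the mutant cannot dehydrogenate the product the dearomatised diol should accumulate as a single enantiomer, the enzyme setting C1 (S) and C2 (R).

Step 2
Reactants: 4 (1S,2R)-1,2-dihydroxycyclohexa-3,5-diene-1-carboxylic acid
Product: 5 methyl (1S,2R)-1,2-dihydroxycyclohexa-3,5-diene-1-carboxylate
Conditions: MeI, KHCO3, DMF, 0 to 20 °C, dark
Reagents that add atoms: iodomethane, CI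
Why: SN2 O-methylation of the potassium carboxylate, in which bicarbonate is too weak to deprotonate the hydroxyls and no acid is present to dehydrate the dienediol, so both stereocentres stay untouched.

Step 3
Reactants: 5 methyl (1S,2R)-1,2-dihydroxycyclohexa-3,5-diene-1-carboxylate
Product: 6 methyl (1S,2R)-1,2-(isopropylidenedioxy)cyclohexa-3,5-diene-1-carboxylate (cis-fused 2,2-dimethyl-1,3-dioxolane on O1 and O2)
Conditions: 2,2-dimethoxypropane, p-TsOH·H2O (cat.), acetone, 0 °C; Et3N quench
Reagents that add atoms: 2,2-dimethoxypropane, COC(C)(C)OC
Why: Acid-catalysed transketalisation with the dimethyl ketal of acetone closes the five-membered dioxolane, which the cis-1,2-diol geometry permits; short exposure to a catalytic sulfonic acid in the cold and an amine quench should keep ionisation of the doubly allylic C2–O bond in check.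

Step 4
Reactants: 6 methyl (1S,2R)-1,2-(isopropylidenedioxy)cyclohexa-3,5-diene-1-carboxylate
Product: 7 [(1R,2R)-1,2-(isopropylidenedioxy)cyclohexa-3,5-dien-1-yl]methanol
Conditions: LiAlH4, Et2O, −20 to 0 °C; Na2SO4·10H2O quench
Reagents that add atoms: none
Why: Hydride reduction of an isolated, non-conjugated ester to the primary alcohol by LiAlH4, to which the ketal and the diene are inert; no bond at a stereocentre is touched.

Step 5
Reactants: 7 [(1R,2R)-1,2-(isopropylidenedioxy)cyclohexa-3,5-dien-1-yl]methanol; 8 benzoyl chloride
Product: 9 [(1R,2R)-1,2-(isopropylidenedioxy)cyclohexa-3,5-dien-1-yl]methyl benzoate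
Conditions: BzCl, pyridine, 4-dimethylaminopyridine (cat.), CH2Cl2, 0 °C; product stored at −20 °C and used promptly
Reagents that add atoms: benzoyl chloride (8), O=C(Cl)c1ccccc1
Why: Nucleophile-catalysed acyl transfer (via the N-benzoylpyridinium ion) to the only free hydroxyl, an unhindered primary alcohol, under non-acidic conditions that spare the ketal and the diene.

Step 6
Reactants: 9 [(1R,2R)-1,2-(isopropylidenedioxy)cyclohexa-3,5-dien-1-yl]methyl benzoate; 1 benzoic acid
Product: 10 [(1S,2R,3R,6R)-3,6-bis(benzoyloxy)-1,2-(isopropylidenedioxy)cyclohex-4-en-1-yl]methyl benzoate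
Conditions: Pd(OAc)2 (5 mol %, pre-stirred with PhCO2H and stripped of AcOH), PhCO2H (6 equiv), PhCO2Li (2 equiv), p-benzoquinone (20 mol %), MnO2 (1.5 equiv), acetone, 23 °C, chloride-free
Reagents that add atoms: benzoic acid (1), OC(=O)c1ccccc1; lithium benzoate, [Li+].[O-]C(=O)c1ccccc1 (in exchange with 1, same benzoate pool)
Why: Proposed new method: the diene unit C3=C4–C5=C6 of 9 should coordinate to divalent palladium through its C7-face, away from the cis-fused dioxolane, free benzoate should then add to the terminus C3 anti to the metal to give a C4–C5–C6 pi-allyl complex of divalent palladium, and, with no chloride occupying the metal, a palladium-bound benzoate made reactive by coordinated p-benzoquinone should shift syn onto C6, releasing zerovalent palladium that the quinone and MnO2 return to the divalent state. The closest known reaction type is the trans-selective 1,4-diacyloxylation of cyclohexa-1,3-dienes catalysed by Pd(OAc)2 and p-benzoquinone without chloride, for which carboxylic acids other than acetic acid have been used in acetone; a diene with a fully substituted, oxygen-bearing carbon beside one terminus has not been put through it. As the step closes no ring there is no mode of closure to assign: only the C3–O and C6–O bonds form and the diene contracts to the C4=C5 alkene. C3 is set by anti attack on the O-face (benzoate cis to O2) and C6 by delivery from the metal on the C7-face (benzoate trans to O1 and to the C3 benzoate), so the ketal, which fixes the face of the metal, controls both. Three selectivities are required, namely complexation on the C7-face, opening attack at C3 and not at C6, and a second C–O bond made from the metal rather than from solution; the ketal, the steric shielding of C6 by the fully substituted C1, and a rigorously chloride-free medium should provide them in that order. The substrate also helps in that C1 has no hydrogen to lose for aromatisation, benzoic acid in acetone is too weak to open the ketal, and a catalytic amount of quinone limits cycloaddition to the diene.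

Step 7
Reactants: 10 [(1S,2R,3R,6R)-3,6-bis(benzoyloxy)-1,2-(isopropylidenedioxy)cyclohex-4-en-1-yl]methyl benzoate
Product: 11 [(1R,2R,3R,6R)-3,6-bis(benzoyloxy)-1,2-dihydroxycyclohex-4-en-1-yl]methyl benzoate (CNP0128482.3)
Conditions: CF3CO2H/H2O (9:1), CH2Cl2, 0 °C; toluene co-evaporation, no basic wash
Reagents that add atoms: none
Why: Acid-catalysed ketal hydrolysis (protonation, opening to the oxocarbenium ion, capture by water) should free the C1 and C2 hydroxyls without touching a stereocentre, the three benzoates being stable to cold aqueous acid, while the absence of any base keeps the cis C3 benzoate from shifting to O2.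

**Compound list**

1 | benzoic acid | OC(=O)c1ccccc1 | starting material
2 | sodium benzoate | [Na+].[O-]C(=O)c1ccccc1 | intermediate
3 | sodium (1S,2R)-1,2-dihydroxycyclohexa-3,5-diene-1-carboxylate | [Na+].[O-]C(=O)[C@@]1(O)[C@H](O)C=CC=C1 | intermediate
4 | (1S,2R)-1,2-dihydroxycyclohexa-3,5-diene-1-carboxylic acid | OC(=O)[C@@]1(O)[C@H](O)C=CC=C1 | intermediate
5 | methyl (1S,2R)-1,2-dihydroxycyclohexa-3,5-diene-1-carboxylate | COC(=O)[C@@]1(O)[C@H](O)C=CC=C1 | intermediate
6 | methyl (1S,2R)-1,2-(isopropylidenedioxy)cyclohexa-3,5-diene-1-carboxylate | COC(=O)[C@@]1(OC(C)(C)O2)[C@H]2C=CC=C1 | intermediate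
7 | [(1R,2R)-1,2-(isopropylidenedioxy)cyclohexa-3,5-dien-1-yl]methanol | OC[C@@]1(OC(C)(C)O2)[C@H]2C=CC=C1 | intermediate
8 | benzoyl chloride | O=C(Cl)c1ccccc1 | starting material
9 | [(1R,2R)-1,2-(isopropylidenedioxy)cyclohexa-3,5-dien-1-yl]methyl benzoate | O=C(OC[C@@]1(OC(C)(C)O2)[C@H]2C=CC=C1)c1ccccc1 | intermediate
10 | [(1S,2R,3R,6R)-3,6-bis(benzoyloxy)-1,2-(isopropylidenedioxy)cyclohex-4-en-1-yl]methyl benzoate | O=C(OC[C@@]1(OC(C)(C)O2)[C@H]2[C@H](OC(=O)c2ccccc2)C=C[C@H]1OC(=O)c1ccccc1)c1ccccc1 | intermediate
11 | [(1R,2R,3R,6R)-3,6-bis(benzoyloxy)-1,2-dihydroxycyclohex-4-en-1-yl]methyl benzoate (CNP0128482.3) | O=C(OC[C@@]1(O)[C@H](O)[C@H](OC(=O)c2ccccc2)C=C[C@H]1OC(=O)c1ccccc1)c1ccccc1 | target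

Total step count: 7
Longest linear sequence: 7 steps (1 to 11); 8 enters at step 5 and 1 is used again at step 6.

**Steps most likely to fail**

1. Step 6 (proposed new method). Several processes could defeat it:
- complexation of the metal on the O-face, or opening attack at C6, either of which leads to the other trans diastereomer;
- arrival of the second benzoate from solution, which gives the cis diester;
- beta-oxygen elimination of the allylpalladium intermediate toward C1–O1;
- loss of the diene by cycloaddition with the quinone.

The fallback uses known chemistry only, sets out from 9 and returns to the route at 10. Dye-sensitised photooxygenation (O2, tetraphenylporphyrin, visible light, CH2Cl2, −78 °C) should add singlet oxygen across C3 and C6 on the C7-face, anti to the dioxolane, to give the 3,6-endoperoxide F1. Thiourea in MeOH should reduce the O–O bond to the cis-3,6-diol F2, both hydroxyls on the C7-face, so that C6 already has the configuration needed. A Mitsunobu reaction with benzoic acid 1 (PPh3, diisopropyl azodicarboxylate, toluene, 0 °C) should then take place at the less hindered C3 carbinol, the C6 carbinol being neopentyl, and invert C3 to give the 3-benzoate F3. Benzoylation of the remaining C6 hydroxyl with 8 (pyridine, 4-dimethylaminopyridine) gives 10.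

2. Step 7. Ketal hydrolysis may be slow, because three nearby acyloxy groups destabilise the oxocarbenium ion. Forcing it could let the cis C3 benzoate shift to O2 through a cyclic orthoacid, or ionise an allylic benzoate.

The fallback changes the diol protection to one removed by fluoride; it sets out from 5 and returns at 11. Et3SiOTf and 2,6-lutidine (CH2Cl2, −78 to 0 °C) should give the bis(triethylsilyl) ether F4. i-Bu2AlH (CH2Cl2, −78 °C) should reduce it to the primary alcohol F5, and 8 with pyridine and 4-dimethylaminopyridine should give the diene benzoate F6. The conditions of step 6, or the photooxygenation sequence above, would then give the bis-silylated tribenzoate F7, the two silyloxy groups shielding the O-face as the ketal does. HF·pyridine in THF at 0 °C should then remove both silyl groups to give 11 without aqueous acid or base.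

3. Step 1. The dienediol acid may rearomatise (acid-promoted dehydration with decarboxylation or carboxyl shift) during acidification, extraction and concentration.

The fallback avoids the free acid; it sets out from the sodium salt 3 and returns at 5. The cell-free broth is freeze-dried without acidification and the crude salt 3 is alkylated directly with MeI in DMF, so that the neutral, more robust ester 5 is the first compound extracted. No new compound is involved.

**Further compounds**

F1 | step 6 | 3,6-endoperoxide of 9 (O–O bridge from C3 to C6 on the C7-face, anti to the dioxolane) | O=C(OC[C@@]1(OC(C)(C)O2)[C@H]2[C@@H]3C=C[C@H]1OO3)c1ccccc1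
F2 | step 6 | cis-3,6-diol: [3,6-dihydroxy-1,2-(isopropylidenedioxy)cyclohex-4-en-1-yl]methyl benzoate, both hydroxyls on the C7-face | O=C(OC[C@@]1(OC(C)(C)O2)[C@H]2[C@@H](O)C=C[C@H]1O)c1ccccc1
F3 | step 6 | 3-benzoate: [3-(benzoyloxy)-6-hydroxy-1,2-(isopropylidenedioxy)cyclohex-4-en-1-yl]methyl benzoate, C3 benzoate on the O-face, C6 hydroxyl on the C7-face | O=C(OC[C@@]1(OC(C)(C)O2)[C@H]2[C@H](OC(=O)c2ccccc2)C=C[C@H]1O)c1ccccc1
F4 | step 7 | methyl (1S,2R)-1,2-bis(triethylsilyloxy)cyclohexa-3,5-diene-1-carboxylate | COC(=O)[C@@]1(O[Si](CC)(CC)CC)[C@H](O[Si](CC)(CC)CC)C=CC=C1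
F5 | step 7 | [(1R,2R)-1,2-bis(triethylsilyloxy)cyclohexa-3,5-dien-1-yl]methanol | OC[C@@]1(O[Si](CC)(CC)CC)[C@H](O[Si](CC)(CC)CC)C=CC=C1
F6 | step 7 | [(1R,2R)-1,2-bis(triethylsilyloxy)cyclohexa-3,5-dien-1-yl]methyl benzoate | O=C(OC[C@@]1(O[Si](CC)(CC)CC)[C@H](O[Si](CC)(CC)CC)C=CC=C1)c1ccccc1
F7 | step 7 | [(1S,2R,3R,6R)-3,6-bis(benzoyloxy)-1,2-bis(triethylsilyloxy)cyclohex-4-en-1-yl]methyl benzoate | O=C(OC[C@@]1(O[Si](CC)(CC)CC)[C@H](O[Si](CC)(CC)CC)[C@H](OC(=O)c2ccccc2)C=C[C@H]1OC(=O)c1ccccc1)c1ccccc1
F0 | step 1 | none | none
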